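We start from a ratio: left-handed product over right-handed product, pooled over the last two readings of each earlier run, where the amounts are largest against the scatter. Call it s, our reading of the selectivity factor.

| setting | beta | eta | flask |
|---|---|---|---|
| left-handed substrate | 19 mM | 19 mM | 19 mM |
| right-handed substrate | 19 mM | 19 mM | 19 mM |
| partner | 38 mM | 38 mM | 38.0 mM |
| racemization catalyst | 38 µM | 38 µM | 38 µM |
| precatalyst | 1.3 mM | 2.8 mM | 1.9 mM |
| impurity | 20 µM | 20 µM | 20 µM |
| remark | run made earlier | run made earlier |  |
| time |  |  | 1.0 h |

| run | time / min | left-handed product / % | right-handed product / % | left-handed substrate / % |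
|---|---|---|---|---|
| beta | 2.50 | 0 | 2 | 49 |
| beta | 8.00 | 12 | 3 | 42 |
| beta | 15.0 | 22 | 14 | 33 |
| beta | 20.0 | 32 | 21 | 26 |
| beta | 30.0 | 45 | 22 | 17 |
| beta | 40.0 | 49 | 28 | 11 |
| beta | 50.0 | 57 | 27 | 7 |
| eta | 4.00 | 6 | 2 | 43 |
| eta | 6.00 | 12 | 5 | 44 |
| eta | 8.00 | 17 | 11 | 35 |
| eta | 15.0 | 38 | 20 | 25 |
| eta | 20.0 | 47 | 24 | 16 |
| eta | 30.0 | 52 | 26 | 9 |
| eta | 50.0 | 59 | 29 | 5 |

(each reading ± 1.5 percentage points)

- free catalyst is single-handed; left-handed substrate and right-handed substrate are mirror images of each other, charged as a racemate, each of them at the stated concentration
- the analysis behind the earlier runs scatters by 1.5 percentage points, standard deviation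
- an excess is below zero if the other one leads

- excess of left-handed product over right-handed product in the product at 6.0 min
- excess of left-handed product over right-handed product in the product at 1.0 h
- part of the left-handed substrate and right-handed substrate charged together that has reacted at 1.0 h

The reading gives s = 1.97. Two extreme versions of the flask frame the excess. If the racemization catalyst turned the substrates instantly, they would stay equal and the products would form in the ratio s at every moment. The excess would then be E, the fast-turning excess, (s − 1)/(s + 1) = 32.7%, at any time. With no turning, left-handed product could not pass the left-handed charge, 50.0%, and the excess would sink toward zero as both substrates were used up.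

The eta run read 59% of left-handed product, more than that cap, so the turning is real. By balance, its right-handed substrate read 7.00% at 50.0 min against 5% left-handed, a gap of 2 percentage points beside a scatter of 1.5 points per reading. We therefore treat the lag as a small correction and commit to E at both times. The products together read 84.0% in the beta run and 88.0% in the eta run at 50.0 min. The flask has more precatalyst than the beta run and runs longer, so we expect its conversion at 1.0 h to stand above the beta reading.

The forecast gives 33%, 33% and 89%, and says of the pooled excess “it doesn't depend on precatalyst loading”.

The flask gives 34.2%, 33.1% and 89.3%.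

    left-handed substrate + racemization catalyst ⇌ right-handed substrate + racemization catalyst, rate k1*[racemization catalyst]*[left-handed substrate] forward; the back reaction follows from the equilibrium constant (k = 150 M⁻¹ s⁻¹)
    partner + free catalyst + left-handed substrate → free catalyst + left-handed product (k = 520 M⁻² s⁻¹)
    partner + precatalyst → free catalyst + spent reagent (k = 0.00290 M⁻¹ s⁻¹)
    free catalyst + impurity → spent catalyst (k = 160 M⁻¹ s⁻¹)
    partner + free catalyst + right-handed substrate → free catalyst + right-handed product (k = 250 M⁻² s⁻¹)

At 1.0 h, the flask's excess of 33.1% stands beside E at 32.7%, with left-handed substrate at 5.28% and right-handed at 5.40%. The forward turning has a half-life of 2.0 min, short against the hour. Now take a neighbour flask with partner cut to 9.5 mM. The same reckoning gives 32.7% again, and the neighbour's products, 14.8% and 7.14%, give an excess of 34.9%. After 1.0 h, that neighbour had 11% of its partner left, the limiting reagent, and 21.9% of its substrates had reacted.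

The data are calculated with made-up constants; noise was put on by code.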